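**Retrosynthetic overview**
1. Target 9 ⇐ C2–O bond formation with shift of the alkene from C1=C2 to C1=C6: a singlet-oxygen ene transposition on the shikimate-type allyl benzoate 7 (key C–O bond, sets C2).
2. 7 ⇐ regioselective hydrolytic opening of the cis-3,4-orthobenzoate 6, which delivers the 3-O-benzoate and the free 4-OH.
3. 6 ⇐ diol 4 by primary benzoylation then secondary acetylation; 4 ⇐ hydride reduction of ester 3.
4. 3 ⇐ (−)-shikimic acid 1, which supplies all seven skeletal carbons and the C3, C4 and C5 stereocentres.
5. No carbocycle is formed: the six-membered ring is that of 1. The only ring made is the temporary dioxolane orthoester (step 1), opened again in step 4.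

Assumption: positions are numbered as in shikimic acid throughout (C1 carries the exocyclic carbon C7; C3, C4, C5 are the shikimate carbinol carbons; C2 and C6 flank C1). The orthoester carbon of 3 to 6 is carried as both epimers, which does not matter because that centre is lost in step 4.

**Route**

Step 1
Reactants: 1 (−)-shikimic acid
Product: 3 methyl 3,4-O-(α-methoxybenzylidene)shikimate (cis-3,4-orthobenzoate with free 5-OH), via methyl shikimate 2 (not isolated)
Conditions: MeOH, camphorsulfonic acid (CSA, 5 mol %), reflux; evaporate; then PhC(OMe)3 (1.5 equiv), MeCN, rt; Et3N quench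
Reagents that add atoms: methanol (CO); trimethyl orthobenzoate (COC(OC)(OC)c1ccccc1)
Why: Fischer esterification followed by acid-catalysed transorthoesterification, in which the five-membered dioxolane closes only across the cis 3,4-diol (as the acetonide does) and leaves the trans 5-OH free; no stereocentre of 1 is touched.

Step 2
Reactants: 3 methyl 3,4-O-(α-methoxybenzylidene)shikimate
Product: 4 3,4-O-(α-methoxybenzylidene)shikimyl alcohol (7-OH and 5-OH free)
Conditions: LiAlH4, THF, −20 to 0 °C; Na2SO4·10H2O quench
Reagents that add atoms: none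
Why: LiAlH4 1,2-reduction of the enoate to the primary allylic alcohol; orthoesters are inert to hydride without a Lewis acid, and the non-acidic quench preserves the orthoester.

Step 3
Reactants: 4 3,4-O-(α-methoxybenzylidene)shikimyl alcohol
Product: 6 5-O-acetyl-7-O-benzoyl-3,4-O-(α-methoxybenzylidene)shikimyl alcohol, via monobenzoate 5 (not isolated)
Conditions: BzCl (1.05 equiv), pyridine, CH2Cl2, −40 °C; then Ac2O, 4-(dimethylamino)pyridine (DMAP, cat.), 0 °C to rt; NaHCO3 work-up
Reagents that add atoms: benzoyl chloride (O=C(Cl)c1ccccc1); acetic anhydride (CC(=O)OC(C)=O)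
Why: kinetically controlled acylation, the primary allylic 7-OH reacting far faster with BzCl at −40 °C than the flanked secondary 5-OH, which is then acetylated under DMAP catalysis; the basic medium preserves the orthoester.

Step 4
Reactants: 6 5-O-acetyl-7-O-benzoyl-3,4-O-(α-methoxybenzylidene)shikimyl alcohol
Product: 7 [(3R,4S,5R)-5-acetoxy-3-(benzoyloxy)-4-hydroxycyclohex-1-en-1-yl]methyl benzoate
Conditions: AcOH–H2O (4:1), rt
Reagents that add atoms: water (O)
Why: acid hydrolysis of the cyclic orthoester via the 2-phenyl-1,3-dioxolan-2-ylium ion and its hemiorthoester, whose stereoelectronically controlled collapse gives the axial ester and equatorial alcohol (the standard orthoester route to axial monoesters of cis-diols); O3 is pseudoaxial and O4 equatorial in the half-chair that keeps O4 and O5 diequatorial, so the benzoyl group ends on O3.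

Step 5
Reactants: 7 [(3R,4S,5R)-5-acetoxy-3-(benzoyloxy)-4-hydroxycyclohex-1-en-1-yl]methyl benzoate
Product: 9 [(3R,4S,5R,6S)-3-acetoxy-5-(benzoyloxy)-4,6-dihydroxycyclohex-1-en-1-yl]methyl benzoate (target), via C2 hydroperoxide 8 (not isolated)
Conditions: O2, meso-tetraphenylporphyrin (TPP, 1 mol %), white LEDs, CDCl3, 0 °C; then PPh3 (1.2 equiv), 0 °C to rt
Reagents that add atoms: dioxygen (O=O)
Why: Proposed new method: a Schenck ene oxygenation used as a stereocontrolled 1,3-transposition on a shikimate-type 1-(acyloxymethyl)cyclohexene, a substrate class on which it has not been shown; singlet oxygen should bond to C2 of the C1=C2 alkene from the face opposite the pseudoaxial 3-OBz, and on that face only the pseudoaxial C6–H (ring side of the alkene, cis effect) stands perpendicular to the alkene plane, so suprafacial hydrogen transfer moves the double bond to C1=C6 and gives the hydroperoxide with C2–O trans to 3-OBz and cis to 5-OAc (2S in shikimate numbering, C6 of the target name), while the pseudoequatorial C3–H and the ester-deactivated lone-side C7–H are not abstracted; the long singlet-oxygen lifetime in CDCl3 offsets the electron-poor alkene, PPh3 reduces the O–O bond with retention at C2, and the closest known reaction type is the Schenck ene reaction of 1-alkylcyclohexenes and of chiral allylic alcohol derivatives.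

**Compound list**
1 | (−)-shikimic acid, (3R,4S,5R)-3,4,5-trihydroxycyclohex-1-ene-1-carboxylic acid | O=C(O)C1=C[C@@H](O)[C@@H](O)[C@H](O)C1 | starting material
2 | methyl shikimate, methyl (3R,4S,5R)-3,4,5-trihydroxycyclohex-1-ene-1-carboxylate | COC(=O)C1=C[C@@H](O)[C@@H](O)[C@H](O)C1 | intermediate (not isolated)
3 | methyl 3,4-O-(α-methoxybenzylidene)shikimate: cyclic methyl orthobenzoate across the cis 3,4-diol, 5-OH free, both epimers at the orthoester carbon | COC(=O)C1=C[C@H]2OC(OC)(c3ccccc3)O[C@H]2[C@H](O)C1 | intermediate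
4 | 3,4-O-(α-methoxybenzylidene)shikimyl alcohol: 3 with CH2OH (C7) in place of CO2Me, 5-OH free | OCC1=C[C@H]2OC(OC)(c3ccccc3)O[C@H]2[C@H](O)C1 | intermediate
5 | 7-O-benzoyl-3,4-O-(α-methoxybenzylidene)shikimyl alcohol (5-OH free) | O=C(OCC1=C[C@H]2OC(OC)(c3ccccc3)O[C@H]2[C@H](O)C1)c1ccccc1 | intermediate (not isolated)
6 | 5-O-acetyl-7-O-benzoyl-3,4-O-(α-methoxybenzylidene)shikimyl alcohol | O=C(OCC1=C[C@H]2OC(OC)(c3ccccc3)O[C@H]2[C@H](OC(C)=O)C1)c1ccccc1 | intermediate
7 | [(3R,4S,5R)-5-acetoxy-3-(benzoyloxy)-4-hydroxycyclohex-1-en-1-yl]methyl benzoate (5-O-acetyl-3,7-di-O-benzoylshikimyl alcohol) | O=C(OCC1=C[C@@H](OC(=O)c2ccccc2)[C@@H](O)[C@H](OC(C)=O)C1)c1ccccc1 | intermediate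
8 | C2 hydroperoxide: 9 with OOH in place of the C2 OH (shikimate numbering), same spatial arrangement, C1=C6 alkene | CC(=O)O[C@@H]1C=C(COC(=O)c2ccccc2)[C@H](OO)[C@@H](OC(=O)c2ccccc2)[C@H]1O | intermediate (not isolated)
9 | [(3R,4S,5R,6S)-3-acetoxy-5-(benzoyloxy)-4,6-dihydroxycyclohex-1-en-1-yl]methyl benzoate, CNP0169028.1 | CC(=O)O[C@@H]1C=C(COC(=O)c2ccccc2)[C@H](O)[C@@H](OC(=O)c2ccccc2)[C@H]1O | target

**Totals**
Total step count: 5. Longest linear sequence: 5 (fully linear from 1).

**Three steps most likely to fail**

Step 5 (the proposed ene transposition). The alkene carries two allylic ester oxygens and may react slowly; hydrogen abstraction at C3 or C7, or attack syn to the 3-OBz, would give isomers. The fallback uses only known chemistry (diene and endoperoxide, as in conduritol syntheses); it sets out from 4 and comes back at 9. Diol 4 is benzoylated at O7 as in step 3 and 5 is isolated. Tf2O and pyridine give the C5 triflate F1. DBU eliminates it to the cyclohexa-1,5-diene F2. Singlet oxygen (TPP, O2, light) adds [4+2] across C2 and C5 on the face opposite the dioxolane to give the endoperoxide F3. Thiourea reduces the O–O bond to the cis-2,5-diol F4. One equivalent of Ac2O with 2,4,6-collidine at −20 °C acetylates the less hindered 5-OH (the 2-OH sits next to the C1 side chain) to give the monoacetate F5. AcOH–H2O then opens the orthoester to 9.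

Step 4 (orthoester opening). The selectivity rests on a modest conformational preference; the 4-benzoate or O3-to-O4 benzoyl migration could compete. The fallback fixes the benzoate position by protecting-group logic; it sets out from 1 and comes back at 7. Shikimic acid 1 with butane-2,3-dione, CH(OMe)3, MeOH and CSA at reflux gives the 4,5-butanediacetal methyl ester F6, in which the trans diol is locked and the 3-OH is free. LiAlH4 gives the diol F7. BzCl (2.5 equiv), pyridine and DMAP give the 3,7-dibenzoate F8. TFA–H2O (9:1) removes the diacetal to give the 4,5-diol F9. AcCl with 2,4,6-collidine in CH2Cl2 at −40 °C acetylates the less hindered equatorial 5-OH (the 4-OH lies between two acyloxy-bearing carbons) to give 7.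

Step 3 (one-pot benzoylation and acetylation). Some benzoylation at O5, and hence mixed esters, is possible. The fallback replaces acyl-electrophile discrimination by alcohol activation; it sets out from 4 and comes back at 6. Mitsunobu esterification (BzOH, PPh3, DIAD, THF, 0 °C, the acid being buffered by the betaine) engages only the unhindered primary allylic alcohol. Monobenzoate 5 is isolated and then acetylated (Ac2O, pyridine, DMAP) to 6. No new compound is made (F0).

**Further compounds**
F1 | step 5 | C5 triflate of 5: 7-O-benzoyl-3,4-O-(α-methoxybenzylidene)-5-O-(trifluoromethanesulfonyl)shikimyl alcohol | O=C(OCC1=C[C@H]2OC(OC)(c3ccccc3)O[C@H]2[C@H](OS(=O)(=O)C(F)(F)F)C1)c1ccccc1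
F2 | step 5 | diene: [3,4-O-(α-methoxybenzylidene)-3,4-dihydroxycyclohexa-1,5-dien-1-yl]methyl benzoate, C3 and C4 as in 5 | O=C(OCC1=C[C@H]2OC(OC)(c3ccccc3)O[C@H]2C=C1)c1ccccc1
F3 | step 5 | endoperoxide: 2,5-epidioxide of F2, O–O bridge on the face opposite the dioxolane, C1=C6 alkene | O2[C@@H]1C=C(COC(=O)c3ccccc3)[C@H](O2)[C@H]4OC(OC)(c5ccccc5)O[C@@H]14
F4 | step 5 | cis-2,5-diol from F3: 7-O-benzoyl-3,4-O-(α-methoxybenzylidene) derivative with 2-OH and 5-OH both trans to the dioxolane oxygens, C1=C6 alkene | O[C@@H]1C=C(COC(=O)c2ccccc2)[C@H](O)[C@H]3OC(OC)(c4ccccc4)O[C@@H]13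
F5 | step 5 | 5-O-acetate of F4 (9 with O3 and O4 still joined in the orthobenzoate) | CC(=O)O[C@@H]1C=C(COC(=O)c2ccccc2)[C@H](O)[C@H]3OC(OC)(c4ccccc4)O[C@@H]13
F6 | step 4 | methyl 4,5-O-[(2S,3S)-2,3-dimethoxybutane-2,3-diyl]shikimate (3-OH free) | COC(=O)C1=C[C@@H](O)[C@H]2O[C@](C)(OC)[C@@](C)(OC)O[C@@H]2C1
F7 | step 4 | 4,5-O-[(2S,3S)-2,3-dimethoxybutane-2,3-diyl]shikimyl alcohol (3-OH and 7-OH free) | OCC1=C[C@@H](O)[C@H]2O[C@](C)(OC)[C@@](C)(OC)O[C@@H]2C1
F8 | step 4 | 3,7-di-O-benzoyl derivative of F7 | O=C(OCC1=C[C@@H](OC(=O)c3ccccc3)[C@H]2O[C@](C)(OC)[C@@](C)(OC)O[C@@H]2C1)c1ccccc1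
F9 | step 4 | [(3R,4S,5R)-3-(benzoyloxy)-4,5-dihydroxycyclohex-1-en-1-yl]methyl benzoate (3,7-di-O-benzoylshikimyl alcohol) | O=C(OCC1=C[C@@H](OC(=O)c2ccccc2)[C@@H](O)[C@H](O)C1)c1ccccc1
F0 | step 3 | none | none
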